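## Retrosynthetic overview

1. Last bond: Stille coupling between a lactone-bearing (E,E)-dienyl iodide and a pyran-bearing (E,E)-dienylstannane (central C–C bond of the tetraene). The two middle CH units come from (E)-1,2-bis(tributylstannyl)ethene.
2. Ring A (γ-lactone) half: the lactone closes directly after a D-proline anti cross-aldol of propanal with an α-quaternary aldehyde; the aldehyde is then oxidised to the methyl ester.
3. Its quaternary/tertiary pair and the (E)-enyne come from an Ireland–Claisen rearrangement with 1,3-chirality transfer from an alkenyl alkynyl carbinol made by CBS reduction (first stereocentre of this half).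
4. Ring B (dihydropyran) half: ring closure by metathesis of a methacrolein mixed acetal, then AlMe3 substitution installs the 2,6-trans methyl. The anti diol pair comes from a chiral phosphoric acid-catalysed γ-silyloxyallylboration of (E)-3-iodo-2-methylacrolein (proposed new step, first stereocentres of this half).
5. Order of ring formation: ring A (step 7) and ring B (step 15) are built in separate branches and joined in step 19.

Assumption 1: (2E)-3-iodo-2-methylprop-2-en-1-ol, diethyl [2-(methoxy(methyl)amino)-2-oxoethyl]phosphonate, 3,3-dimethoxy-2-methylprop-1-ene and (E)-1,2-bis(tributylstannyl)ethene are bought as catalogue compounds.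

Assumption 2: senses of induction are taken by analogy: in the CBS reduction the alkenyl arm is the large group and the silylalkynyl arm the small one; (R)-TRIP sends the allyl unit to the Re face of the aldehyde as it does with benzaldehyde; D-proline gives the mirror image of the L-proline aldol.

Assumption 3: the two acetals of steps 14 and 15 are carried as epimer mixtures at the acetal carbon, which is ionised in step 16.

## Route

Step 1
Reactants: 1 1,1-dimethoxypropan-2-one; 2 diethyl [2-(methoxy(methyl)amino)-2-oxoethyl]phosphonate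
Product: 3 (2E)-N,4,4-trimethoxy-N,3-dimethylbut-2-enamide
Conditions: NaH, THF, 0 → 23 °C
Reagents that add atoms: none
Why: Horner–Wadsworth–Emmons olefination of the methyl ketone puts the bulkier dimethoxymethyl group trans to the amide, giving the (E)-enamide (minor Z isomer removed by chromatography); no stereocentre is formed.

Step 2
Reactants: 3 (2E)-N,4,4-trimethoxy-N,3-dimethylbut-2-enamide; 4 ethynyltrimethylsilane
Product: 6 (4E)-6,6-dimethoxy-5-methyl-1-(trimethylsilyl)hex-4-en-1-yn-3-one, via lithium acetylide 5 (not isolated)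
Conditions: 4, n-BuLi, THF, −78 °C; then 3, −78 → 0 °C; sat. aq. NH4Cl
Reagents that add atoms: n-butyllithium, [Li]C(C)CC (lithium only in 5)
Why: Weinreb ketone synthesis, in which the chelated tetrahedral adduct collapses only on work-up, so the acetylide adds once and in 1,2-fashion to give the cross-conjugated ynone.

Step 3
Reactants: 6 (4E)-6,6-dimethoxy-5-methyl-1-(trimethylsilyl)hex-4-en-1-yn-3-one
Product: 7 (3R,4E)-6,6-dimethoxy-5-methyl-1-(trimethylsilyl)hex-4-en-1-yn-3-ol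
Conditions: (R)-2-methyl-CBS-oxazaborolidine (20 mol %), catecholborane, CH2Cl2, −78 °C; aqueous work-up
Reagents that add atoms: none
Why: Corey–Bakshi–Shibata reduction, a metal-free oxazaborolidine-catalysed hydride transfer, sets the first stereocentre: the ketone binds the catalyst boron anti to the larger β,β-disubstituted alkenyl arm and hydride is delivered to one face to give the (3R)-carbinol.

Step 4
Reactants: 7 (3R,4E)-6,6-dimethoxy-5-methyl-1-(trimethylsilyl)hex-4-en-1-yn-3-ol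
Product: 8 (3R,4E)-6,6-dimethoxy-5-methyl-1-(trimethylsilyl)hex-4-en-1-yn-3-yl propanoate
Conditions: (EtCO)2O, DMAP (cat.), pyridine, CH2Cl2, 0 → 23 °C
Reagents that add atoms: propanoic anhydride, CCC(=O)OC(=O)CC
Why: DMAP-catalysed O-acylation of the secondary alcohol, with retention at the carbinol carbon.

Step 5
Reactants: 8 (3R,4E)-6,6-dimethoxy-5-methyl-1-(trimethylsilyl)hex-4-en-1-yn-3-yl propanoate
Product: 12 methyl (2R,3R,4E)-3-(dimethoxymethyl)-2,3-dimethylhept-4-en-6-ynoate, via silyl ketene acetal 9 (not isolated), via bis-silyl Claisen ester 10 (not isolated), via potassium carboxylate 11 (not isolated)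
Conditions: LiN(iPr)2, Me3SiCl, THF, −78 → 50 °C; then K2CO3, MeOH, 23 °C; then MeI, DMF, 23 °C
Reagents that add atoms: iodomethane, [CH3]I (ester methyl of 12); chlorotrimethylsilane, C[Si](C)(C)Cl (silicon only in 9 and 10)
Why: Ireland–Claisen rearrangement, in which the kinetic E(O)-enolate gives the (E)-silyl ketene acetal and a chair transition state with the alkynyl group equatorial (the Z-methyl group penalises the alternative by A(1,3) strain) transfers the carbinol chirality to the (2R,3R) tertiary/quaternary pair and the (E)-alkene, the allyl terminus reacting in preference to the silylalkyne; methanolysis then removes both silyl groups and O-methylation gives the ester.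

Step 6
Reactants: 12 methyl (2R,3R,4E)-3-(dimethoxymethyl)-2,3-dimethylhept-4-en-6-ynoate
Product: 13 methyl (2R,3R,4E)-3-formyl-2,3-dimethylhept-4-en-6-ynoate
Conditions: CF3CO2H/H2O, CHCl3, 0 °C
Reagents that add atoms: water, O
Why: acid-catalysed acetal hydrolysis unmasks the α-quaternary aldehyde, which has no α-hydrogen and so can neither epimerise nor self-condense.

Step 7
Reactants: 13 methyl (2R,3R,4E)-3-formyl-2,3-dimethylhept-4-en-6-ynoate; 14 propanal
Product: 16 (2R)-2-[(2S,3R,4R)-3-[(1E)-but-1-en-3-yn-1-yl]-3,4-dimethyl-5-oxooxolan-2-yl]propanal, via hydroxy aldehyde 15 (not isolated)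
Conditions: D-proline (30 mol %), 14 (3 equiv, syringe pump), DMF, 4 °C; then camphorsulfonic acid (0.5 equiv), CH2Cl2, 23 °C
Reagents that add atoms: none
Why: proline-catalysed direct cross-aldol (enamine catalysis, Houk–List transition state) with propanal as the only enolisable partner gives, under catalyst control, the anti aldol with the (S)-carbinol and (R)-methyl centres, and the acid then closes ring A by lactonisation of the γ-hydroxy ester, helped by the adjacent quaternary carbon.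

Step 8
Reactants: 16 (2R)-2-[(2S,3R,4R)-3-[(1E)-but-1-en-3-yn-1-yl]-3,4-dimethyl-5-oxooxolan-2-yl]propanal
Product: 18 methyl (2R)-2-[(2S,3R,4R)-3-[(1E)-but-1-en-3-yn-1-yl]-3,4-dimethyl-5-oxooxolan-2-yl]propanoate, via lactone acid 17 (not isolated)
Conditions: NaClO2, NaH2PO4, 2-methylbut-2-ene, tBuOH/H2O, 0 °C; then Me3SiCHN2, MeOH/PhMe, 0 °C
Reagents that add atoms: NaClO2 (sodium chlorite), [Na+].[O-]Cl=O; (trimethylsilyl)diazomethane, C[Si](C)(C)C=[N+]=[N-]
Why: Pinnick oxidation converts the aldehyde to the acid under buffered conditions that neither epimerise the α-centre nor eliminate the β-acyloxy group, and diazoalkane O-methylation gives the methyl ester.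

Step 9
Reactants: 18 methyl (2R)-2-[(2S,3R,4R)-3-[(1E)-but-1-en-3-yn-1-yl]-3,4-dimethyl-5-oxooxolan-2-yl]propanoate
Product: 20 methyl (2R)-2-[(2S,3R,4R)-3-[(1E,3E)-4-iodobuta-1,3-dien-1-yl]-3,4-dimethyl-5-oxooxolan-2-yl]propanoate, via dienylzirconocene chloride 19 (not isolated)
Conditions: Cp2Zr(H)Cl, THF, 23 °C, dark; then iodine, −20 °C
Reagents that add atoms: iodine, [I][I]; Cp2Zr(H)Cl, [H][Zr](Cl)(C1C=CC=C1)C1C=CC=C1 (zirconium only in 19)
Why: syn hydrozirconation of the terminal alkyne puts zirconium on the terminal carbon and iodinolysis with retention gives the (E,E)-dienyl iodide, ester and lactone being tolerated at 23 °C.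

Step 10
Reactants: 21 but-3-en-2-one
Product: 22 2-[(tert-butyldimethylsilyl)oxy]buta-1,3-diene
Conditions: tBuMe2SiOTf, Et3N, CH2Cl2, 0 °C
Reagents that add atoms: tert-butyldimethylsilyl trifluoromethanesulfonate, CC(C)(C)[Si](C)(C)OS(=O)(=O)C(F)(F)F
Why: soft enolisation and O-silylation of the enone gives the 2-silyloxy diene.

Step 11
Reactants: 22 2-[(tert-butyldimethylsilyl)oxy]buta-1,3-diene
Product: 23 tert-butyl(dimethyl){[(2E)-4-(4,4,5,5-tetramethyl-1,3,2-dioxaborolan-2-yl)but-2-en-2-yl]oxy}silane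
Conditions: pinacolborane, Ni(cod)2 (2.5 mol %), PCy3 (2.5 mol %), PhMe, 23 °C
Reagents that add atoms: pinacolborane, CC1(C)OBOC1(C)C
Why: nickel-hydride 1,4-hydroboration of the 2-substituted diene through the s-cis π-allyl delivers hydrogen to C1 and boron to C4, so the new methyl is cis and the silyloxy group trans to CH2B.

Step 12
Reactants: 24 (2E)-3-iodo-2-methylprop-2-en-1-ol
Product: 25 (2E)-3-iodo-2-methylprop-2-enal
Conditions: MnO2, CH2Cl2, 23 °C
Reagents that add atoms: none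
Why: MnO2 oxidises the allylic alcohol to the enal selectively and leaves the vinyl iodide untouched.

Step 13
Reactants: 25 (2E)-3-iodo-2-methylprop-2-enal; 23 tert-butyl(dimethyl){[(2E)-4-(4,4,5,5-tetramethyl-1,3,2-dioxaborolan-2-yl)but-2-en-2-yl]oxy}silane
Product: 26 (1E,3S,4R)-4-[(tert-butyldimethylsilyl)oxy]-1-iodo-2,4-dimethylhexa-1,5-dien-3-ol
Conditions: (R)-TRIP [(R)-3,3′-bis(2,4,6-triisopropylphenyl)-1,1′-binaphthyl-2,2′-diyl hydrogen phosphate] (5 mol %), 23 (1.5 equiv), 4 Å MS, PhMe, −30 → 0 °C; aq. NaHCO3 work-up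
Reagents that add atoms: none
Why: Proposed new method: chiral phosphoric acid-catalysed γ-silyloxyallylboration, in which the acid activates the pinacol boronate by hydrogen bonding to a boronate oxygen, the addition runs through a closed chair Zimmerman–Traxler transition state with the aldehyde substituent equatorial so that the γ-methyl group (cis to CH2B) ends syn and the γ-silyloxy group (trans to CH2B) anti to the new hydroxyl, and (R)-TRIP directs attack to the Re face, setting (3S) and the silyl-protected tertiary carbinol (4R) in one C–C bond formation; the closest known reactions are the phosphoric acid-catalysed allyl- and crotylboration of aldehydes with pinacol boronates and γ-alkoxyallylboration with stoichiometric chiral boranes, neither shown for a γ,γ-disubstituted γ-silyloxy reagent.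

Step 14
Reactants: 26 (1E,3S,4R)-4-[(tert-butyldimethylsilyl)oxy]-1-iodo-2,4-dimethylhexa-1,5-dien-3-ol; 27 3,3-dimethoxy-2-methylprop-1-ene
Product: 28 tert-butyl{[(3R,4S,5E)-6-iodo-4-[(1-methoxy-2-methylprop-2-en-1-yl)oxy]-3,5-dimethylhexa-1,5-dien-3-yl]oxy}dimethylsilane (acetal epimers)
Conditions: pyridinium p-toluenesulfonate (10 mol %), 27 (5 equiv), 5 Å MS, PhMe, 50 °C
Reagents that add atoms: none
Why: acid-catalysed transacetalisation, driven by removal of methanol, attaches the 2-methylallyl acetal that supplies C5, C6 and the C5 methyl of ring B.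

Step 15
Reactants: 28 tert-butyl{[(3R,4S,5E)-6-iodo-4-[(1-methoxy-2-methylprop-2-en-1-yl)oxy]-3,5-dimethylhexa-1,5-dien-3-yl]oxy}dimethylsilane
Product: 29 tert-butyl{[(2S,3R)-2-[(1E)-1-iodoprop-1-en-2-yl]-6-methoxy-3,5-dimethyl-3,6-dihydro-2H-pyran-3-yl]oxy}dimethylsilane (C6 epimers)
Conditions: second-generation Hoveyda–Grubbs catalyst [RuCl2(H2IMes)(=CH-C6H4-2-OiPr)] (10 mol %), PhMe, 80 °C
Reagents that add atoms: none
Why: ring-closing metathesis of the monosubstituted and the 1,1-disubstituted alkene forms ring B with its trisubstituted C4=C5 bond, driven by loss of ethene, while the trisubstituted iodoalkene is inert.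

Step 16
Reactants: 29 tert-butyl{[(2S,3R)-2-[(1E)-1-iodoprop-1-en-2-yl]-6-methoxy-3,5-dimethyl-3,6-dihydro-2H-pyran-3-yl]oxy}dimethylsilane
Product: 30 tert-butyl{[(2S,3R,6S)-2-[(1E)-1-iodoprop-1-en-2-yl]-3,5,6-trimethyl-3,6-dihydro-2H-pyran-3-yl]oxy}dimethylsilane
Conditions: AlMe3 (3 equiv), CH2Cl2, −78 → −20 °C; aqueous work-up
Reagents that add atoms: AlMe3 (trimethylaluminium), C[Al](C)C
Why: AlMe3 ionises the allylic acetal to a Ferrier-type allyl oxocarbenium ion and transfers methyl to C6 anti to the C2 substituent (the usual 2,6-trans outcome of C-glycosylation of such cations), setting (6S).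

Step 17
Reactants: 30 tert-butyl{[(2S,3R,6S)-2-[(1E)-1-iodoprop-1-en-2-yl]-3,5,6-trimethyl-3,6-dihydro-2H-pyran-3-yl]oxy}dimethylsilane
Product: 31 (2S,3R,6S)-2-[(1E)-1-iodoprop-1-en-2-yl]-3,5,6-trimethyl-3,6-dihydro-2H-pyran-3-ol
Conditions: Bu4NF, THF, 50 °C
Reagents that add atoms: none
Why: fluoride-mediated cleavage of the tertiary silyl ether; the vinyl iodide has no β-hydrogen on the substituted carbon and cannot eliminate.

Step 18
Reactants: 31 (2S,3R,6S)-2-[(1E)-1-iodoprop-1-en-2-yl]-3,5,6-trimethyl-3,6-dihydro-2H-pyran-3-ol; 32 (E)-1,2-bis(tributylstannyl)ethene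
Product: 33 (2S,3R,6S)-3,5,6-trimethyl-2-[(2E,4E)-5-(tributylstannyl)penta-2,4-dien-2-yl]-3,6-dihydro-2H-pyran-3-ol
Conditions: Pd2(dba)3 (5 mol %), AsPh3 (20 mol %), 32 (3 equiv), N-methylpyrrolidone, 23 °C, dark
Reagents that add atoms: none
Why: Stille coupling at zerovalent palladium joins the vinyl iodide to one end of the excess distannane with retention of both alkene geometries, giving the (E,E)-dienylstannane.

Step 19
Reactants: 20 methyl (2R)-2-[(2S,3R,4R)-3-[(1E,3E)-4-iodobuta-1,3-dien-1-yl]-3,4-dimethyl-5-oxooxolan-2-yl]propanoate; 33 (2S,3R,6S)-3,5,6-trimethyl-2-[(2E,4E)-5-(tributylstannyl)penta-2,4-dien-2-yl]-3,6-dihydro-2H-pyran-3-ol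
Product: 34 methyl (2R)-2-[(2S,3R,4R)-3-[(1E,3E,5E,7E)-8-[(2S,3R,6S)-3-hydroxy-3,5,6-trimethyl-3,6-dihydro-2H-pyran-2-yl]nona-1,3,5,7-tetraen-1-yl]-3,4-dimethyl-5-oxooxolan-2-yl]propanoate
Conditions: Pd2(dba)3 (5 mol %), AsPh3 (20 mol %), N-methylpyrrolidone, 23 °C, dark
Reagents that add atoms: none
Why: Stille coupling joins the two (E,E)-dienes with retention to give the all-(E) tetraene under neutral conditions that tolerate the free tertiary alcohol, the ester and the lactone.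

## Compound list

1 | 1,1-dimethoxypropan-2-one | CC(=O)C(OC)OC | starting material
2 | diethyl [2-(methoxy(methyl)amino)-2-oxoethyl]phosphonate | CCOP(=O)(CC(=O)N(C)OC)OCC | starting material
3 | (2E)-N,4,4-trimethoxy-N,3-dimethylbut-2-enamide | CON(C)C(=O)/C=C(\C)C(OC)OC | intermediate
4 | ethynyltrimethylsilane | C#C[Si](C)(C)C | starting material
5 | lithium (trimethylsilyl)acetylide | [Li]C#C[Si](C)(C)C | intermediate (not isolated)
6 | (4E)-6,6-dimethoxy-5-methyl-1-(trimethylsilyl)hex-4-en-1-yn-3-one | C[Si](C)(C)C#CC(=O)/C=C(\C)C(OC)OC | intermediate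
7 | (3R,4E)-6,6-dimethoxy-5-methyl-1-(trimethylsilyl)hex-4-en-1-yn-3-ol | C[Si](C)(C)C#C[C@H](O)/C=C(\C)C(OC)OC | intermediate
8 | (3R,4E)-6,6-dimethoxy-5-methyl-1-(trimethylsilyl)hex-4-en-1-yn-3-yl propanoate | CCC(=O)O[C@@H](C#C[Si](C)(C)C)/C=C(\C)C(OC)OC | intermediate
9 | trimethyl{[(1E)-1-{[(3R,4E)-6,6-dimethoxy-5-methyl-1-(trimethylsilyl)hex-4-en-1-yn-3-yl]oxy}prop-1-en-1-yl]oxy}silane | C/C=C(/O[Si](C)(C)C)O[C@@H](C#C[Si](C)(C)C)/C=C(\C)C(OC)OC | intermediate (not isolated)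
10 | trimethylsilyl (2R,3R,4E)-3-(dimethoxymethyl)-2,3-dimethyl-7-(trimethylsilyl)hept-4-en-6-ynoate | C[Si](C)(C)OC(=O)[C@H](C)[C@](C)(C(OC)OC)/C=C/C#C[Si](C)(C)C | intermediate (not isolated)
11 | potassium (2R,3R,4E)-3-(dimethoxymethyl)-2,3-dimethylhept-4-en-6-ynoate | [K+].[O-]C(=O)[C@H](C)[C@](C)(C(OC)OC)/C=C/C#C | intermediate (not isolated)
12 | methyl (2R,3R,4E)-3-(dimethoxymethyl)-2,3-dimethylhept-4-en-6-ynoate | COC(=O)[C@H](C)[C@](C)(C(OC)OC)/C=C/C#C | intermediate
13 | methyl (2R,3R,4E)-3-formyl-2,3-dimethylhept-4-en-6-ynoate | COC(=O)[C@H](C)[C@](C)(C=O)/C=C/C#C | intermediate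
14 | propanal | CCC=O | starting material
15 | methyl (2R,3R,4E)-3-[(1S,2R)-1-hydroxy-2-methyl-3-oxopropyl]-2,3-dimethylhept-4-en-6-ynoate | O=C[C@H](C)[C@H](O)[C@](C)(/C=C/C#C)[C@@H](C)C(=O)OC | intermediate (not isolated)
16 | (2R)-2-[(2S,3R,4R)-3-[(1E)-but-1-en-3-yn-1-yl]-3,4-dimethyl-5-oxooxolan-2-yl]propanal | O=C[C@H](C)[C@@H]1OC(=O)[C@H](C)[C@@]1(C)/C=C/C#C | intermediate
17 | (2R)-2-[(2S,3R,4R)-3-[(1E)-but-1-en-3-yn-1-yl]-3,4-dimethyl-5-oxooxolan-2-yl]propanoic acid | OC(=O)[C@H](C)[C@@H]1OC(=O)[C@H](C)[C@@]1(C)/C=C/C#C | intermediate (not isolated)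
18 | methyl (2R)-2-[(2S,3R,4R)-3-[(1E)-but-1-en-3-yn-1-yl]-3,4-dimethyl-5-oxooxolan-2-yl]propanoate | COC(=O)[C@H](C)[C@@H]1OC(=O)[C@H](C)[C@@]1(C)/C=C/C#C | intermediate
19 | chloridobis(cyclopentadienyl)[(1E,3E)-4-{(2S,3R,4R)-2-[(2R)-1-methoxy-1-oxopropan-2-yl]-3,4-dimethyl-5-oxooxolan-3-yl}buta-1,3-dien-1-yl]zirconium | COC(=O)[C@H](C)[C@@H]1OC(=O)[C@H](C)[C@@]1(C)/C=C/C=C/[Zr](Cl)(C2C=CC=C2)C3C=CC=C3 | intermediate (not isolated)
20 | methyl (2R)-2-[(2S,3R,4R)-3-[(1E,3E)-4-iodobuta-1,3-dien-1-yl]-3,4-dimethyl-5-oxooxolan-2-yl]propanoate | COC(=O)[C@H](C)[C@@H]1OC(=O)[C@H](C)[C@@]1(C)/C=C/C=C/I | intermediate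
21 | but-3-en-2-one | CC(=O)C=C | starting material
22 | 2-[(tert-butyldimethylsilyl)oxy]buta-1,3-diene | C=CC(=C)O[Si](C)(C)C(C)(C)C | intermediate
23 | tert-butyl(dimethyl){[(2E)-4-(4,4,5,5-tetramethyl-1,3,2-dioxaborolan-2-yl)but-2-en-2-yl]oxy}silane | C/C(O[Si](C)(C)C(C)(C)C)=C\CB1OC(C)(C)C(C)(C)O1 | intermediate
24 | (2E)-3-iodo-2-methylprop-2-en-1-ol | OC/C(C)=C/I | starting material
25 | (2E)-3-iodo-2-methylprop-2-enal | O=C/C(C)=C/I | intermediate
26 | (1E,3S,4R)-4-[(tert-butyldimethylsilyl)oxy]-1-iodo-2,4-dimethylhexa-1,5-dien-3-ol | I/C=C(\C)[C@H](O)[C@](C)(O[Si](C)(C)C(C)(C)C)C=C | intermediate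
27 | 3,3-dimethoxy-2-methylprop-1-ene | C=C(C)C(OC)OC | starting material
28 | tert-butyl{[(3R,4S,5E)-6-iodo-4-[(1-methoxy-2-methylprop-2-en-1-yl)oxy]-3,5-dimethylhexa-1,5-dien-3-yl]oxy}dimethylsilane | I/C=C(\C)[C@H](OC(OC)C(C)=C)[C@](C)(O[Si](C)(C)C(C)(C)C)C=C | intermediate
29 | tert-butyl{[(2S,3R)-2-[(1E)-1-iodoprop-1-en-2-yl]-6-methoxy-3,5-dimethyl-3,6-dihydro-2H-pyran-3-yl]oxy}dimethylsilane | I/C=C(\C)[C@@H]1OC(OC)C(C)=C[C@@]1(C)O[Si](C)(C)C(C)(C)C | intermediate
30 | tert-butyl{[(2S,3R,6S)-2-[(1E)-1-iodoprop-1-en-2-yl]-3,5,6-trimethyl-3,6-dihydro-2H-pyran-3-yl]oxy}dimethylsilane | I/C=C(\C)[C@@H]1O[C@@H](C)C(C)=C[C@@]1(C)O[Si](C)(C)C(C)(C)C | intermediate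
31 | (2S,3R,6S)-2-[(1E)-1-iodoprop-1-en-2-yl]-3,5,6-trimethyl-3,6-dihydro-2H-pyran-3-ol | I/C=C(\C)[C@@H]1O[C@@H](C)C(C)=C[C@@]1(C)O | intermediate
32 | (E)-1,2-bis(tributylstannyl)ethene | CCCC[Sn](CCCC)(CCCC)/C=C/[Sn](CCCC)(CCCC)CCCC | starting material
33 | (2S,3R,6S)-3,5,6-trimethyl-2-[(2E,4E)-5-(tributylstannyl)penta-2,4-dien-2-yl]-3,6-dihydro-2H-pyran-3-ol | CCCC[Sn](CCCC)(CCCC)/C=C/C=C(\C)[C@@H]1O[C@@H](C)C(C)=C[C@@]1(C)O | intermediate
34 | methyl (2R)-2-[(2S,3R,4R)-3-[(1E,3E,5E,7E)-8-[(2S,3R,6S)-3-hydroxy-3,5,6-trimethyl-3,6-dihydro-2H-pyran-2-yl]nona-1,3,5,7-tetraen-1-yl]-3,4-dimethyl-5-oxooxolan-2-yl]propanoate | COC(=O)[C@H](C)[C@@H]1OC(=O)[C@H](C)[C@@]1(C)/C=C/C=C/C=C/C=C(\C)[C@@H]1O[C@@H](C)C(C)=C[C@@]1(C)O | target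

## Step count and risks

Total steps: 19. Longest linear sequence: 10 (steps 1 to 9, then step 19); the pyran branch is 9 (steps 10, 11, 13 to 19).

**Step 13 (proposed new allylboration).** Risks: the γ,γ-disubstituted pinacol boronate may add slowly, the acid may protodesilylate the enol ether, and the enantioselectivity is untested. The fallback uses known chemistry, sets out from 25 and returns at 26. Wittig olefination of 25 with Ph3P=C(Me)CO2Et gives ethyl (2E,4E)-5-iodo-2,4-dimethylpenta-2,4-dienoate F1, and iBu2AlH reduction gives (2E,4E)-5-iodo-2,4-dimethylpenta-2,4-dien-1-ol F2. Sharpless asymmetric epoxidation [Ti(OiPr)4, D-(−)-diethyl tartrate, tBuOOH, 4 Å MS, −20 °C] gives [(2R,3R)-3-[(1E)-1-iodoprop-1-en-2-yl]-2-methyloxiran-2-yl]methanol F3. Ti(OiPr)4-mediated opening with benzoic acid at the allylic epoxide carbon remote from the hydroxyl, with inversion, gives (2R,3S,4E)-1,2-dihydroxy-5-iodo-2,4-dimethylpent-4-en-3-yl benzoate F4. TEMPO/PhI(OAc)2 oxidation of the primary alcohol gives (2S,3S,4E)-2-hydroxy-5-iodo-2,4-dimethyl-1-oxopent-4-en-3-yl benzoate F5, and methylenation with Ph3P=CH2 gives (3R,4S,5E)-3-hydroxy-6-iodo-3,5-dimethylhexa-1,5-dien-4-yl benzoate F6. Silylation with tBuMe2SiOTf and 2,6-lutidine gives (3R,4S,5E)-3-[(tert-butyldimethylsilyl)oxy]-6-iodo-3,5-dimethylhexa-1,5-dien-4-yl benzoate F7, and reductive removal of the benzoate with iBu2AlH at −78 °C (which avoids base-induced silyl migration) gives 26.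

**Step 7 (proline cross-aldol on a hindered α-quaternary aldehyde).** Risks: slow addition and competing propanal self-aldol. The fallback sets out from 13 and returns at 16, replacing the enamine aldol by an allylmetal addition followed by alkene cleavage. (S)-TRIP-catalysed crotylboration of 13 with (E)-crotylboronic acid pinacol ester (known, anti-selective) gives methyl (2R,3R,4E)-3-[(1S,2S)-1-hydroxy-2-methylbut-3-en-1-yl]-2,3-dimethylhept-4-en-6-ynoate F8. Camphorsulfonic acid closes the lactone to (3R,4R,5S)-5-[(2S)-but-3-en-2-yl]-4-[(1E)-but-1-en-3-yn-1-yl]-3,4-dimethyloxolan-2-one F9. Lemieux–Johnson cleavage of the terminal vinyl group (OsO4 cat., NaIO4, 2,6-lutidine, dioxane/H2O), which is less hindered than the enyne alkene, gives 16.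

**Step 15 (ring-closing metathesis).** Risk: the vinyl group on a fully substituted carbon and the 1,1-disubstituted partner may not engage. The fallback sets out from 26 and returns at 29, closing ring B by olefination instead of metathesis and bypassing 28. Esterification of 26 with 2-(diethoxyphosphoryl)propanoic acid (N,N′-dicyclohexylcarbodiimide, DMAP) gives (1E,3S,4R)-4-[(tert-butyldimethylsilyl)oxy]-1-iodo-2,4-dimethylhexa-1,5-dien-3-yl 2-(diethoxyphosphoryl)propanoate F10. Cleavage of the vinyl group (OsO4 cat., NaIO4) gives (1E,3S,4S)-4-[(tert-butyldimethylsilyl)oxy]-1-iodo-2,4-dimethyl-5-oxopent-1-en-3-yl 2-(diethoxyphosphoryl)propanoate F11. Intramolecular Horner–Wadsworth–Emmons reaction (LiCl, iPr2NEt, MeCN) gives the ring-enforced Z-lactone (5R,6S)-5-[(tert-butyldimethylsilyl)oxy]-6-[(1E)-1-iodoprop-1-en-2-yl]-3,5-dimethyl-5,6-dihydro-2H-pyran-2-one F12. iBu2AlH at −78 °C gives (5R,6S)-5-[(tert-butyldimethylsilyl)oxy]-6-[(1E)-1-iodoprop-1-en-2-yl]-3,5-dimethyl-5,6-dihydro-2H-pyran-2-ol F13, and methanol with pyridinium p-toluenesulfonate gives 29.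

Further compounds

F1 | step 13 | ethyl (2E,4E)-5-iodo-2,4-dimethylpenta-2,4-dienoate | CCOC(=O)/C(C)=C/C(C)=C/I
F2 | step 13 | (2E,4E)-5-iodo-2,4-dimethylpenta-2,4-dien-1-ol | OC/C(C)=C/C(C)=C/I
F3 | step 13 | [(2R,3R)-3-[(1E)-1-iodoprop-1-en-2-yl]-2-methyloxiran-2-yl]methanol | OC[C@@]1(C)O[C@@H]1/C(C)=C/I
F4 | step 13 | (2R,3S,4E)-1,2-dihydroxy-5-iodo-2,4-dimethylpent-4-en-3-yl benzoate | I/C=C(\C)[C@H](OC(=O)c1ccccc1)[C@](C)(O)CO
F5 | step 13 | (2S,3S,4E)-2-hydroxy-5-iodo-2,4-dimethyl-1-oxopent-4-en-3-yl benzoate | I/C=C(\C)[C@H](OC(=O)c1ccccc1)[C@](C)(O)C=O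
F6 | step 13 | (3R,4S,5E)-3-hydroxy-6-iodo-3,5-dimethylhexa-1,5-dien-4-yl benzoate | I/C=C(\C)[C@H](OC(=O)c1ccccc1)[C@](C)(O)C=C
F7 | step 13 | (3R,4S,5E)-3-[(tert-butyldimethylsilyl)oxy]-6-iodo-3,5-dimethylhexa-1,5-dien-4-yl benzoate | I/C=C(\C)[C@H](OC(=O)c1ccccc1)[C@](C)(O[Si](C)(C)C(C)(C)C)C=C
F8 | step 7 | methyl (2R,3R,4E)-3-[(1S,2S)-1-hydroxy-2-methylbut-3-en-1-yl]-2,3-dimethylhept-4-en-6-ynoate | C=C[C@H](C)[C@H](O)[C@](C)(/C=C/C#C)[C@@H](C)C(=O)OC
F9 | step 7 | (3R,4R,5S)-5-[(2S)-but-3-en-2-yl]-4-[(1E)-but-1-en-3-yn-1-yl]-3,4-dimethyloxolan-2-one | C=C[C@H](C)[C@@H]1OC(=O)[C@H](C)[C@@]1(C)/C=C/C#C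
F10 | step 15 | (1E,3S,4R)-4-[(tert-butyldimethylsilyl)oxy]-1-iodo-2,4-dimethylhexa-1,5-dien-3-yl 2-(diethoxyphosphoryl)propanoate | I/C=C(\C)[C@H](OC(=O)C(C)P(=O)(OCC)OCC)[C@](C)(O[Si](C)(C)C(C)(C)C)C=C
F11 | step 15 | (1E,3S,4S)-4-[(tert-butyldimethylsilyl)oxy]-1-iodo-2,4-dimethyl-5-oxopent-1-en-3-yl 2-(diethoxyphosphoryl)propanoate | I/C=C(\C)[C@H](OC(=O)C(C)P(=O)(OCC)OCC)[C@](C)(O[Si](C)(C)C(C)(C)C)C=O
F12 | step 15 | (5R,6S)-5-[(tert-butyldimethylsilyl)oxy]-6-[(1E)-1-iodoprop-1-en-2-yl]-3,5-dimethyl-5,6-dihydro-2H-pyran-2-one | I/C=C(\C)[C@@H]1OC(=O)C(C)=C[C@@]1(C)O[Si](C)(C)C(C)(C)C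
F13 | step 15 | (5R,6S)-5-[(tert-butyldimethylsilyl)oxy]-6-[(1E)-1-iodoprop-1-en-2-yl]-3,5-dimethyl-5,6-dihydro-2H-pyran-2-ol | I/C=C(\C)[C@@H]1OC(O)C(C)=C[C@@]1(C)O[Si](C)(C)C(C)(C)C
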